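**Strategy.** The cyclohexane ring is disconnected between the ring CH that bears the 3-hydroxypropyl arm and the ring carbon of the exocyclic C=C(CH3)CHO unit. That ring carbon is the β-carbon of an (E)-2-methylenal whose β-hydrogen lies cis to the aldehyde, so the derived N-benzyl imine can steer rhodium into this C–H bond. Its addition across a tethered internal alkene closes the six-membered ring, sets the ring CH stereocentre, generates the propyl arm by hydrogen transfer and leaves the tetrasubstituted enal with the natural geometry. The precursor is an acyclic pentaene hydroxy-enal built from sulcatone, homoprenyl bromide, propyne and (S)-citronellal through a stereospecific ketone allylboration.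

Key step: step 14

Assumption: (+)-sparteine and (+)-MIB are purchasable, and both ligands induce in the sense of the established models for carbamate lithiation and amino-alcohol-catalysed organozinc addition.

**Step 1**
Reactants: 1 6-methylhept-5-en-2-one (sulcatone)
Product: 2 (E)-7-hydroxy-6-methylhept-5-en-2-one
Conditions: SeO2 (0.3 equiv), tBuOOH, salicylic acid (cat.), CH2Cl2, 0 °C to rt
Reagents that add atoms: selenium dioxide, O=[Se]=O; tert-butyl hydroperoxide (reoxidant), CC(C)(C)OO
Why: SeO2-catalysed allylic oxidation (ene reaction, then [2,3]-sigmatropic shift) should hydroxylate only the (E)-methyl of the gem-dimethyl alkene and leave the methyl ketone alone, any over-oxidised enal being removed by chromatography.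

**Step 2**
Reactants: 2 (E)-7-hydroxy-6-methylhept-5-en-2-one
Product: 3 (E)-7-((tert-butyldimethylsilyl)oxy)-6-methylhept-5-en-2-one
Conditions: TBSCl, imidazole, DMF, rt
Reagents that add atoms: tert-butyldimethylsilyl chloride, C[Si](C)(Cl)C(C)(C)C
Why: Routine silylation of a primary allylic alcohol masks the future aldehyde carbon through the organometallic steps.

**Step 3**
Reactants: 4 5-bromo-2-methylpent-2-ene; 5 propyne
Product: 9 (Z)-1-iodo-2,6-dimethylhepta-1,5-diene, via Grignard reagent 6 (not isolated), via alkylcopper 7 (not isolated), via alkenylcopper 8 (not isolated)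
Conditions: Mg, Et2O, reflux; CuBr·SMe2, Et2O/Me2S, −45 °C; propyne, −25 °C; I2, THF, −50 to 0 °C
Reagents that add atoms: iodine, II
Why: Normant carbocupration adds the alkylcopper syn across propyne with copper on the terminal carbon, so iodinolysis with retention should give the iodide with iodine cis to the homoprenyl chain (Z).

**Step 4**
Reactants: 9 (Z)-1-iodo-2,6-dimethylhepta-1,5-diene
Product: 11 2-[(Z)-2,6-dimethylhepta-1,5-dien-1-yl]-4,4,5,5-tetramethyl-1,3,2-dioxaborolane, via alkenyllithium 10 (not isolated)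
Conditions: tBuLi (2.1 equiv), Et2O, −78 °C; iPrOBpin, −78 °C to rt
Reagents that add atoms: 2-isopropoxy-4,4,5,5-tetramethyl-1,3,2-dioxaborolane, CC(C)OB1OC(C)(C)C(C)(C)O1
Why: Lithium–iodine exchange and borylation of the alkenyllithium both proceed with retention of alkene geometry.

**Step 5**
Reactants: 12 3-((tert-butyldimethylsilyl)oxy)propan-1-ol
Product: 13 3-((tert-butyldimethylsilyl)oxy)propyl N,N-diisopropylcarbamate
Conditions: iPr2NC(O)Cl, Et3N, CH2Cl2, reflux
Reagents that add atoms: N,N-diisopropylcarbamoyl chloride, CC(C)N(C(C)C)C(Cl)=O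
Why: O-carbamoylation installs the directing and leaving group needed for enantioselective α-lithiation.

**Step 6**
Reactants: 13 3-((tert-butyldimethylsilyl)oxy)propyl N,N-diisopropylcarbamate; 11 (Z)-alkenyl pinacol boronate
Product: 16 (S,Z)-tert-butyl((5,9-dimethyl-3-(4,4,5,5-tetramethyl-1,3,2-dioxaborolan-2-yl)deca-4,8-dien-1-yl)oxy)dimethylsilane, via lithiated carbamate 14 (not isolated), via boronate complex 15 (not isolated)
Conditions: sBuLi, (+)-sparteine, Et2O, −78 °C; 11, −78 °C; MgBr2·OEt2, then 35 °C
Reagents that add atoms: none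
Why: Lithiation–borylation: sparteine-mediated deprotonation should give the configurationally stable (R)-α-lithio carbamate, which is borylated with retention and then undergoes a stereospecific 1,2-metallate shift of the alkenyl group with inversion, giving the (S)-allylic boronate with the alkene geometry intact.

**Step 7**
Reactants: 16 (S,Z)-allylic pinacol boronate; 3 (E)-7-((tert-butyldimethylsilyl)oxy)-6-methylhept-5-en-2-one
Product: 19 (2E,6S,7S,8E)-1,11-bis((tert-butyldimethylsilyl)oxy)-2,6,7-trimethyl-7-(4-methylpent-3-en-1-yl)undeca-2,8-dien-6-ol, via butyl ate complex 17 (not isolated), via borinic ester 18 (not isolated)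
Conditions: nBuLi, THF, −78 °C; (CF3CO)2O, −78 °C; 3, −78 °C to rt; aq. NaOH work-up
Reagents that add atoms: none
Why: Ketone allylboration through the more reactive borinic ester in a closed chair transition state: the bond forms at the γ-carbon, the α-substituent sits equatorial (it would otherwise clash with the cis γ-chain), so the boron-bearing stereocentre is relayed to the quaternary carbon (S) and an (E)-alkene results, while the ketone places methyl axial and its longer arm equatorial, which sets the tertiary carbinol (S).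

**Step 8**
Reactants: 19 bis-silyl ether tertiary alcohol
Product: 21 (2E,6S,7S,10E)-12-((tert-butyldimethylsilyl)oxy)-6-[(E)-4-((tert-butyldimethylsilyl)oxy)but-1-en-1-yl]-7-hydroxy-2,6,7,11-tetramethyldodeca-2,10-dienal, via allylic alcohol 20 (not isolated)
Conditions: SeO2 (0.5 equiv), tBuOOH, CH2Cl2, rt; then MnO2, CH2Cl2, rt
Reagents that add atoms: selenium dioxide, O=[Se]=O; tert-butyl hydroperoxide (reoxidant), CC(C)(C)OO
Why: Allylic oxidation should take place only at the (E)-methyl of the one remaining gem-dimethyl alkene, because the other trisubstituted alkene is deactivated by its allylic silyloxy group, and MnO2 then converts the allylic alcohol into the (E)-enal.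

**Step 9**
Reactants: 22 (S)-citronellal
Product: 24 (S)-3,7-dimethyloct-6-en-1-yne, via alkenyl nonaflate 23 (not isolated)
Conditions: C4F9SO2F, phosphazene base P2-Et (2.5 equiv), DMF, −30 °C to rt
Reagents that add atoms: none
Why: One-pot O-sulfonylation of the aldehyde enolate and β-elimination of the alkenyl nonaflate give the terminal alkyne with unchanged carbon count, and the methyl-bearing stereocentre is not touched.

**Step 10**
Reactants: 24 (S)-3,7-dimethyloct-6-en-1-yne; 21 chain enal
Product: 27 (R)-bis-allylic alcohol, that is 19 with the homoprenyl terminus extended to –CH2CH2CH=C(CH3)–CH(OH)–CH=CH–CH(CH3)–CH2CH2CH=C(CH3)2 (carbinol R, methyl-bearing carbon S, all alkenes E), via alkenylborane 25 (not isolated), via alkenylzinc 26 (not isolated)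
Conditions: 24 (3 equiv), Cy2BH, toluene, 0 °C to rt; Me2Zn (4 equiv), −78 °C; (+)-MIB (10 mol %); then 21, −20 to 0 °C; aq. NH4Cl
Reagents that add atoms: none
Why: Syn hydroboration of the alkyne, boron-to-zinc transmetalation and amino-alcohol-catalysed 1,2-addition of the (E)-alkenylzinc to the enal; (+)-MIB directs attack to the Re face (mirror image of the known sense of (−)-MIB) and so should set the carbinol as R, with the excess reagent absorbing the free tertiary hydroxyl.

**Step 11**
Reactants: 27 (R)-bis-allylic alcohol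
Product: 28 (R)-acetate of 27
Conditions: Ac2O, pyridine, DMAP (cat.), CH2Cl2, 0 °C
Reagents that add atoms: acetic anhydride, CC(=O)OC(C)=O
Why: DMAP-catalysed acylation esterifies the secondary alcohol, while the hindered tertiary alcohol does not react at 0 °C.

**Step 12**
Reactants: 28 acetate bis-silyl ether
Product: 29 acetate diol (primary allylic alcohol and 3-hydroxypropenyl alcohol free)
Conditions: HF·pyridine, pyridine, THF, 0 °C to rt
Reagents that add atoms: none
Why: Buffered fluoride cleaves both primary silyl ethers without ionising or transposing the bis-allylic acetate.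

**Step 13**
Reactants: 29 acetate diol
Product: 30 acyclic (E)-hydroxy enal (cyclisation precursor)
Conditions: MnO2, CH2Cl2, rt
Reagents that add atoms: none
Why: MnO2 oxidises only the allylic primary alcohol, so the saturated primary alcohol and the tertiary alcohol stay free; the enal is used at once.

**Step 14**
Reactants: 30 acyclic (E)-hydroxy enal
Product: 33 CNP0259235.1 (target), via N-benzyl imine 31 (not isolated), via cyclic imine 32 (not isolated)
Conditions: BnNH2, 4 Å molecular sieves, toluene, rt; [RhCl(coe)2]2 (5 mol %), 4-(Me2N)C6H4PEt2 (10 mol %), toluene, 50 °C; wet silica gel, rt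
Reagents that add atoms: water (imine hydrolysis), O
Why: Condensation gives the α,β-unsaturated N-benzyl aldimine 31, whose nitrogen brings monovalent rhodium to the β-C–H bond cis to the C=N group; oxidative addition forms a five-membered aza-rhodacycle hydride, the tethered (E)-alkene inserts into Rh–H with rhodium on the carbon next to the quaternary centre, and C–C reductive elimination forms the ring bond before hydrolysis returns the aldehyde. The closest known reaction type is the rhodium-catalysed intramolecular alkylation of α,β-unsaturated imines by chelation-assisted alkenyl C–H activation (hydroalkenylation of a tethered alkene), known for five-membered carbocycles and, with aryl imines, for six-membered rings. The ring closes in the 6-exo-trig mode, the 7-endo alternative needing a larger rhodacycle. The new ring CH stereocentre is set under substrate control: its side chain takes the pseudo-axial position to escape allylic 1,3-strain with the chelated azadiene and then lies syn to the small axial hydroxyl rather than to the methyl group of the neighbouring carbinol carbon, and anti to the axial chain on the quaternary carbon, which corresponds to R. The geometry of the tetrasubstituted alkene is fixed by the chelate, because the new C–C bond must form cis to the imine carbon, and this is the required isomer since the starting enal is E. Chemoselectivity rests on the fact that only this alkene can reach the metallacycle in a six-membered closure, the others being trisubstituted or remote.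

**Compound list**

1 | 6-methylhept-5-en-2-one (sulcatone) | CC(=O)CCC=C(C)C | starting material
2 | (E)-7-hydroxy-6-methylhept-5-en-2-one | CC(=O)CC/C=C(\C)CO | intermediate
3 | (E)-7-((tert-butyldimethylsilyl)oxy)-6-methylhept-5-en-2-one | CC(=O)CC/C=C(\C)CO[Si](C)(C)C(C)(C)C | intermediate
4 | 5-bromo-2-methylpent-2-ene | CC(C)=CCCBr | starting material
5 | propyne | CC#C | starting material
6 | (4-methylpent-3-en-1-yl)magnesium bromide | CC(C)=CCC[Mg]Br | intermediate
7 | (4-methylpent-3-en-1-yl)copper | CC(C)=CCC[Cu] | intermediate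
8 | [(Z)-2,6-dimethylhepta-1,5-dien-1-yl]copper | [Cu]/C=C(/C)CCC=C(C)C | intermediate
9 | (Z)-1-iodo-2,6-dimethylhepta-1,5-diene | I/C=C(/C)CCC=C(C)C | intermediate
10 | [(Z)-2,6-dimethylhepta-1,5-dien-1-yl]lithium | [Li]/C=C(/C)CCC=C(C)C | intermediate
11 | 2-[(Z)-2,6-dimethylhepta-1,5-dien-1-yl]-4,4,5,5-tetramethyl-1,3,2-dioxaborolane | CC1(C)OB(/C=C(/C)CCC=C(C)C)OC1(C)C | intermediate
12 | 3-((tert-butyldimethylsilyl)oxy)propan-1-ol | OCCCO[Si](C)(C)C(C)(C)C | starting material
13 | 3-((tert-butyldimethylsilyl)oxy)propyl N,N-diisopropylcarbamate | CC(C)N(C(C)C)C(=O)OCCCO[Si](C)(C)C(C)(C)C | intermediate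
14 | (R)-1-lithio-3-((tert-butyldimethylsilyl)oxy)propyl N,N-diisopropylcarbamate (sparteine complex) | [Li][C@H](CCO[Si](C)(C)C(C)(C)C)OC(=O)N(C(C)C)C(C)C | intermediate
15 | lithium boronate complex of 14 and 11 | [Li+].CC1(C)O[B-](OC1(C)C)(/C=C(/C)CCC=C(C)C)[C@H](CCO[Si](C)(C)C(C)(C)C)OC(=O)N(C(C)C)C(C)C | intermediate
16 | (S,Z)-tert-butyl((5,9-dimethyl-3-(4,4,5,5-tetramethyl-1,3,2-dioxaborolan-2-yl)deca-4,8-dien-1-yl)oxy)dimethylsilane | CC1(C)OB(OC1(C)C)[C@@H](CCO[Si](C)(C)C(C)(C)C)/C=C(/C)CCC=C(C)C | intermediate
17 | lithium B-butyl boronate complex of 16 | [Li+].CCCC[B-]1(OC(C)(C)C(C)(C)O1)[C@@H](CCO[Si](C)(C)C(C)(C)C)/C=C(/C)CCC=C(C)C | intermediate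
18 | 2,3-dimethyl-3-(trifluoroacetoxy)butan-2-yl B-butyl borinate of the (S,Z)-allyl unit | CCCCB(OC(C)(C)C(C)(C)OC(=O)C(F)(F)F)[C@@H](CCO[Si](C)(C)C(C)(C)C)/C=C(/C)CCC=C(C)C | intermediate
19 | (2E,6S,7S,8E)-1,11-bis((tert-butyldimethylsilyl)oxy)-2,6,7-trimethyl-7-(4-methylpent-3-en-1-yl)undeca-2,8-dien-6-ol | CC(C)=CCC[C@@](C)(/C=C/CCO[Si](C)(C)C(C)(C)C)[C@@](C)(O)CC/C=C(\C)CO[Si](C)(C)C(C)(C)C | intermediate
20 | (E)-allylic alcohol from oxidation of the homoprenyl terminus of 19 | OC/C(C)=C/CC[C@@](C)(/C=C/CCO[Si](C)(C)C(C)(C)C)[C@@](C)(O)CC/C=C(\C)CO[Si](C)(C)C(C)(C)C | intermediate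
21 | (2E,6S,7S,10E)-12-((tert-butyldimethylsilyl)oxy)-6-[(E)-4-((tert-butyldimethylsilyl)oxy)but-1-en-1-yl]-7-hydroxy-2,6,7,11-tetramethyldodeca-2,10-dienal | O=C/C(C)=C/CC[C@@](C)(/C=C/CCO[Si](C)(C)C(C)(C)C)[C@@](C)(O)CC/C=C(\C)CO[Si](C)(C)C(C)(C)C | intermediate
22 | (S)-citronellal | O=CC[C@@H](C)CCC=C(C)C | starting material
23 | (S)-3,7-dimethylocta-1,6-dien-1-yl nonafluorobutanesulfonate (E/Z mixture) | O=S(=O)(OC=C[C@@H](C)CCC=C(C)C)C(F)(F)C(F)(F)C(F)(F)C(F)(F)F | intermediate
24 | (S)-3,7-dimethyloct-6-en-1-yne | C#C[C@@H](C)CCC=C(C)C | intermediate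
25 | dicyclohexyl[(S,E)-3,7-dimethylocta-1,6-dien-1-yl]borane | C1CCCCC1B(C1CCCCC1)/C=C/[C@@H](C)CCC=C(C)C | intermediate
26 | methyl[(S,E)-3,7-dimethylocta-1,6-dien-1-yl]zinc | C[Zn]/C=C/[C@@H](C)CCC=C(C)C | intermediate
27 | (R)-bis-allylic alcohol with the full carbon skeleton, both silyl ethers and the tertiary alcohol | O[C@H](/C=C/[C@@H](C)CCC=C(C)C)/C(C)=C/CC[C@@](C)(/C=C/CCO[Si](C)(C)C(C)(C)C)[C@@](C)(O)CC/C=C(\C)CO[Si](C)(C)C(C)(C)C | intermediate
28 | (R)-acetate of 27 | CC(=O)O[C@H](/C=C/[C@@H](C)CCC=C(C)C)/C(C)=C/CC[C@@](C)(/C=C/CCO[Si](C)(C)C(C)(C)C)[C@@](C)(O)CC/C=C(\C)CO[Si](C)(C)C(C)(C)C | intermediate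
29 | acetate diol (both primary alcohols free) | CC(=O)O[C@H](/C=C/[C@@H](C)CCC=C(C)C)/C(C)=C/CC[C@@](C)(/C=C/CCO)[C@@](C)(O)CC/C=C(\C)CO | intermediate
30 | acyclic (E)-hydroxy enal, cyclisation precursor | CC(=O)O[C@H](/C=C/[C@@H](C)CCC=C(C)C)/C(C)=C/CC[C@@](C)(/C=C/CCO)[C@@](C)(O)CC/C=C(\C)C=O | intermediate
31 | (E)-N-benzyl aldimine of 30 | CC(=O)O[C@H](/C=C/[C@@H](C)CCC=C(C)C)/C(C)=C/CC[C@@](C)(/C=C/CCO)[C@@](C)(O)CC/C=C(\C)/C=N/Cc1ccccc1 | intermediate
32 | cyclised N-benzyl imine of the target | CC(=O)O[C@H](/C=C/[C@@H](C)CCC=C(C)C)/C(C)=C/CC[C@@]1(C)[C@H](CCCO)/C(=C(/C)\C=N\Cc1ccccc1)CC[C@]1(C)O | intermediate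
33 | CNP0259235.1 | CC(=O)O[C@H](/C=C/[C@@H](C)CCC=C(C)C)/C(C)=C/CC[C@@]1(C)[C@H](CCCO)/C(=C(/C)C=O)CC[C@]1(C)O | target

**Totals.** Total step count: 14. Longest linear sequence: 10 steps (steps 3, 4, 6, 7, 8, 10, 11, 12, 13, 14).

**Steps most likely to fail**

1. Step 14 (key step). What may go wrong: the low-valent rhodium may insert into the bis-allylic acetate (ionisation and loss of the ester); reversible hydride insertion may move the disubstituted alkene toward the primary alcohol; and slow reductive elimination at the hindered carbon may erode facial selectivity. Fallback (sets out from 19, returns at 33): the ring is closed before the acetate and the polyene chain exist. HF·pyridine removes both silyl ethers of 19 to give the triol F1, and MnO2 oxidises only its allylic alcohol to the hydroxy enal F2. Benzylamine converts F2 into the N-benzyl imine F3, the same rhodium catalyst cyclises it to the cyclic imine F4, and hydrolysis gives the ring enal F5. TBSCl and imidazole silylate its primary alcohol to the silyl ether F6. SeO2/tBuOOH oxidises the homoprenyl terminus to the allylic alcohol F7, which MnO2 takes on to the dialdehyde F8. The alkenylzinc 26 (from 24 via 25) with (+)-MIB should add to the less hindered chain enal rather than to the fully substituted ring enal, giving the bis-allylic alcohol F9. Ac2O/pyridine/DMAP gives the acetate F10, and HF·pyridine releases 33.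

2. Step 7. What may go wrong: weak discrimination between the methyl group and the four-carbon arm of ketone 3 in the chair transition state (epimers at the carbinol carbon), and enolisation of the dialkyl ketone by the hindered borinic ester. Fallback (sets out from 16, returns at 19): the borinic ester 18 made from 16 is added instead to but-3-en-2-one, whose planar conjugated vinyl group is a better-defined equatorial substituent, giving the vinyl carbinol F11. 9-BBN hydroborates only its monosubstituted vinyl group to the alkylborane F12. A B-alkyl Suzuki coupling (Pd(dppf)Cl2, AsPh3, Cs2CO3, DMF/THF/H2O) with the iodide silyl ether F13, made from commercial (E)-3-iodo-2-methylprop-2-en-1-ol and TBSCl, then gives 19.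

3. Step 10. What may go wrong: erosion of facial selectivity, because the zinc alkoxide of the free tertiary alcohol competes with the amino alcohol for zinc, together with background methyl transfer. Fallback (sets out from 21 and 24, returns at 27): the carbinol centre is set in an alkynylation and the alkene geometry afterwards. Alkyne 24 and Me2Zn give the alkynylzinc F14. With the ProPhenol ligand enantiomer that directs Re-face attack (Ph3PO additive, toluene), F14 adds to 21 to give the propargylic alcohol F15. NaAlH2(OCH2CH2OMe)2 (Red-Al) in THF then reduces the propargylic alcohol by trans-hydroalumination to the (E)-allylic alcohol 27.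

**Further compounds**

F1 | step 14 | (2E,6S,7S,8E)-2,6,7-trimethyl-7-(4-methylpent-3-en-1-yl)undeca-2,8-diene-1,6,11-triol | CC(C)=CCC[C@@](C)(/C=C/CCO)[C@@](C)(O)CC/C=C(\C)CO
F2 | step 14 | hydroxy enal from F1 | CC(C)=CCC[C@@](C)(/C=C/CCO)[C@@](C)(O)CC/C=C(\C)C=O
F3 | step 14 | N-benzyl imine of F2 | CC(C)=CCC[C@@](C)(/C=C/CCO)[C@@](C)(O)CC/C=C(\C)/C=N/Cc1ccccc1
F4 | step 14 | cyclic imine from F3 | CC(C)=CCC[C@@]1(C)[C@H](CCCO)/C(=C(/C)\C=N\Cc1ccccc1)CC[C@]1(C)O
F5 | step 14 | ring enal with homoprenyl side chain | CC(C)=CCC[C@@]1(C)[C@H](CCCO)/C(=C(/C)C=O)CC[C@]1(C)O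
F6 | step 14 | silyl ether of F5 | CC(C)=CCC[C@@]1(C)[C@H](CCCO[Si](C)(C)C(C)(C)C)/C(=C(/C)C=O)CC[C@]1(C)O
F7 | step 14 | allylic alcohol from F6 | OC/C(C)=C/CC[C@@]1(C)[C@H](CCCO[Si](C)(C)C(C)(C)C)/C(=C(/C)C=O)CC[C@]1(C)O
F8 | step 14 | dialdehyde | O=C/C(C)=C/CC[C@@]1(C)[C@H](CCCO[Si](C)(C)C(C)(C)C)/C(=C(/C)C=O)CC[C@]1(C)O
F9 | step 14 | (R)-bis-allylic alcohol of the cyclised series | O[C@H](/C=C/[C@@H](C)CCC=C(C)C)/C(C)=C/CC[C@@]1(C)[C@H](CCCO[Si](C)(C)C(C)(C)C)/C(=C(/C)C=O)CC[C@]1(C)O
F10 | step 14 | silyl ether of the target | CC(=O)O[C@H](/C=C/[C@@H](C)CCC=C(C)C)/C(C)=C/CC[C@@]1(C)[C@H](CCCO[Si](C)(C)C(C)(C)C)/C(=C(/C)C=O)CC[C@]1(C)O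
F11 | step 7 | (3S,4S,5E)-7-((tert-butyldimethylsilyl)oxy)-3,4-dimethyl-4-(4-methylpent-3-en-1-yl)hepta-1,5-dien-3-ol | CC(C)=CCC[C@@](C)(/C=C/CCO[Si](C)(C)C(C)(C)C)[C@@](C)(O)C=C
F12 | step 7 | B-alkyl-9-borabicyclo[3.3.1]nonane from F11 | CC(C)=CCC[C@@](C)(/C=C/CCO[Si](C)(C)C(C)(C)C)[C@@](C)(O)CCB1C2CCCC1CCC2
F13 | step 7 | (E)-tert-butyl((3-iodo-2-methylallyl)oxy)dimethylsilane | CC(C)(C)[Si](C)(C)OC/C(C)=C/I
F14 | step 10 | methyl[(S)-3,7-dimethyloct-6-en-1-yn-1-yl]zinc | C[Zn]C#C[C@@H](C)CCC=C(C)C
F15 | step 10 | (S)-propargylic alcohol (same spatial arrangement as 27) | O[C@H](C#C[C@@H](C)CCC=C(C)C)/C(C)=C/CC[C@@](C)(/C=C/CCO[Si](C)(C)C(C)(C)C)[C@@](C)(O)CC/C=C(\C)CO[Si](C)(C)C(C)(C)C
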